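**Plan**

1. Retrosynthesis (flavan numbered O1, C2–C4, C4a–C8a; flavonol ring B primed). Cuts, in order: the eight O-benzyl groups; the pyrone ring of the flavonol (chalcone from an aryl aldehyde and an acetophenone, then oxidative cyclisation); the C4–C2' bond (Friedel–Crafts); the C3–O and C4–O bonds (dihydroxylation of a flav-3-ene); the O1–C8a aryl ether bond; the C2–C3 bond (alkynylation of 3,4-dibenzyloxybenzaldehyde).
2. Forward: bromoaryl alkyne → (R)-propargylic alcohol → (Z)-allylic alcohol → pyran ring of the flavan by aryne O-arylation (a 2H-chromene) → 3,4-diol → arylation at C4 by a dithiane-masked 3,4,5-tribenzyloxybenzaldehyde → 3-O-benzylation and unmasking → flavonol annulation → hydrogenolysis.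
3. Enabling feature: ring A of the flavan carries O1 on C8a, and the neighbouring C8 is an unsubstituted CH with the C7 oxygen on its other side. A C8≡C8a aryne is therefore a 3-alkoxyaryne polarised for attack at C8a, and a cis C3=C4 bond on C4a holds the C2 oxygen in the ring plane beside C8a.
4. Stereochemistry: C2 comes from the catalyst-controlled alkynylation and is kept because the C2–O bond is never broken. C3 comes from osmylation anti to the C2 aryl group. C4 comes from attack of the arene on the C4 cation anti to the C3 oxygen (all-trans, 2R,3S,4S).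

Key step: step 5

Assumption: in step 3 (S)-BINOL is taken to deliver the R carbinol, as recalled for aromatic aldehydes with aryl alkynes in this catalyst system; if the carbinol proved S, (R)-BINOL would be used instead.

**Route**

Step 1
Reactants: 1 2-bromo-4-hydroxybenzaldehyde
Product: 2 4-(benzyloxy)-2-bromobenzaldehyde
Conditions: BnBr, K2CO3, DMF, rt
Reagents that add atoms: benzyl bromide, BrCc1ccccc1
Why: Williamson etherification of the phenoxide with a benzylic halide, to which the aldehyde and the aryl bromide are inert.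

Step 2
Reactants: 2 4-(benzyloxy)-2-bromobenzaldehyde
Product: 3 4-(benzyloxy)-2-bromo-1-ethynylbenzene
Conditions: dimethyl (1-diazo-2-oxopropyl)phosphonate, K2CO3, MeOH/THF, 0 °C → rt
Reagents that add atoms: dimethyl (1-diazo-2-oxopropyl)phosphonate, CC(=O)C(=[N+]=[N-])P(=O)(OC)OC
Why: Ohira–Bestmann (Seyferth–Gilbert) homologation, in which the diazo carbon becomes the terminal alkyne carbon under conditions mild enough for the aryl bromide and the benzyl ether.

Step 3
Reactants: 3 4-(benzyloxy)-2-bromo-1-ethynylbenzene, 4 3,4-bis(benzyloxy)benzaldehyde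
Product: 6 (1R)-1-[3,4-bis(benzyloxy)phenyl]-3-[4-(benzyloxy)-2-bromophenyl]prop-2-yn-1-ol, via alkynylzinc 5 (not isolated)
Conditions: 3 (2 equiv), Et2Zn, toluene, reflux; then (S)-BINOL (20 mol %), Ti(OiPr)4 (50 mol %), CH2Cl2, rt; then 4, rt
Reagents that add atoms: none
Why: Catalytic asymmetric addition of an alkynylzinc to an aromatic aldehyde, in which the chiral titanium binaphtholate selects the aldehyde face and so sets the future C2 centre by catalyst control.

Step 4
Reactants: 6 (1R)-1-[3,4-bis(benzyloxy)phenyl]-3-[4-(benzyloxy)-2-bromophenyl]prop-2-yn-1-ol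
Product: 7 (1S,2Z)-1-[3,4-bis(benzyloxy)phenyl]-3-[4-(benzyloxy)-2-bromophenyl]prop-2-en-1-ol
Conditions: H2 (1 atm), Pd/CaCO3 poisoned with Pb(OAc)2 (Lindlar catalyst), quinoline, EtOAc, rt
Reagents that add atoms: none
Why: Lindlar semihydrogenation adds H2 syn to give the Z alkene, while the poisoned catalyst should spare the aryl bromide, the benzyl ethers and the carbinol C–O bond; the descriptor changes from R to S only through the priority rules.

Step 5
Reactants: 7 (1S,2Z)-1-[3,4-bis(benzyloxy)phenyl]-3-[4-(benzyloxy)-2-bromophenyl]prop-2-en-1-ol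
Product: 10 (2S)-7-(benzyloxy)-2-[3,4-bis(benzyloxy)phenyl]-2H-chromene, via aryne alkoxide 8 (not isolated), via 8-lithiochromene 9 (not isolated)
Conditions: LiTMP (2.2 equiv), THF, −78 °C → 0 °C; aq. NH4Cl
Reagents that add atoms: none
Why: LiTMP forms the lithium alkoxide and then removes the only arene hydrogen ortho to bromine (the one between Br and OBn); loss of LiBr gives the 3-alkoxyaryne 8, whose triple bond spans the future C8 and C8a, and the alkoxide oxygen adds in the ring plane to C8a to leave the aryllithium 9 at C8, which is protonated. The closest known reaction types are the benzyne cyclisation of a tethered alkoxide onto a base-generated aryne and the meta-selective addition of nucleophiles to 3-alkoxyarynes. The pyran ring closes in a 6-exo-dig sense with respect to the aryne bond. No stereocentre is formed; the C2 centre from step 3 is carried through with retention because oxygen is the reacting atom and the C2–O bond is never broken, which avoids the benzylic ionisation at C2 that a closure in the opposite sense would risk. The step needs O–C8a over O–C8 bond formation: the C7 benzyloxy group beside the triple bond makes C8a the flatter, more electrophilic terminus and stabilises the carbanion developing at C8, and the Z-alkene tether can reach only C8a (six-membered against a strained seven-membered ring). Capture by the amine is disfavoured by the hindered base and by the planar tether that holds the alkoxide next to C8a.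

Step 6
Reactants: 10 (2S)-7-(benzyloxy)-2-[3,4-bis(benzyloxy)phenyl]-2H-chromene
Product: 11 (2R,3S,4S)-7-(benzyloxy)-2-[3,4-bis(benzyloxy)phenyl]-3,4-dihydro-2H-chromene-3,4-diol
Conditions: OsO4 (2 mol %), N-methylmorpholine N-oxide, acetone/H2O, 0 °C → rt
Reagents that add atoms: osmium tetroxide, O=[Os](=O)(=O)=O; N-methylmorpholine N-oxide, C[N+]1([O-])CCOCC1; water, O (both oxygens pass to the alkene from OsO4, which is refilled from the N-oxide and water)
Why: Upjohn syn-dihydroxylation of the C3=C4 bond from the face anti to the C2 aryl group sets C3 trans to C2 (and C4 cis to C3) by substrate control, as in the cis-hydroxylation of flav-3-enes.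

Step 7
Reactants: 12 3,4,5-tris(benzyloxy)benzaldehyde
Product: 13 2-[3,4,5-tris(benzyloxy)phenyl]-1,3-dithiane
Conditions: HS(CH2)3SH, BF3·OEt2 (10 mol %), CH2Cl2, 0 °C → rt
Reagents that add atoms: propane-1,3-dithiol, SCCCS
Why: Lewis acid-catalysed dithioacetalisation turns the deactivating formyl group into an acid-stable sp3 mask, so that the ring stays nucleophilic at its two equivalent free positions.

Step 8
Reactants: 11 (2R,3S,4S)-7-(benzyloxy)-2-[3,4-bis(benzyloxy)phenyl]-3,4-dihydro-2H-chromene-3,4-diol, 13 2-[3,4,5-tris(benzyloxy)phenyl]-1,3-dithiane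
Product: 14 (2R,3S,4S)-7-(benzyloxy)-2-[3,4-bis(benzyloxy)phenyl]-4-[2,3,4-tris(benzyloxy)-6-(1,3-dithian-2-yl)phenyl]-3,4-dihydro-2H-chromen-3-ol
Conditions: 13 (2 equiv), Sc(OTf)3 (10 mol %), 4 Å MS, CH2Cl2, −20 °C → rt
Reagents that add atoms: none
Why: Friedel–Crafts alkylation, the acid condensation of a flavan-3,4-diol with an electron-rich arene: the C4 cation (stabilised by the para 7-benzyloxy group) is taken up by the one kind of free position of 13 (ortho and para to benzyloxy groups), and attack anti to the C3 hydroxyl should set C4 trans to C3 by substrate control.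

Step 9
Reactants: 14 (2R,3S,4S)-7-(benzyloxy)-2-[3,4-bis(benzyloxy)phenyl]-4-[2,3,4-tris(benzyloxy)-6-(1,3-dithian-2-yl)phenyl]-3,4-dihydro-2H-chromen-3-ol
Product: 15 (2R,3S,4S)-3,7-bis(benzyloxy)-2-[3,4-bis(benzyloxy)phenyl]-4-[2,3,4-tris(benzyloxy)-6-(1,3-dithian-2-yl)phenyl]-3,4-dihydro-2H-chromene
Conditions: NaH, BnBr, Bu4NI (cat.), DMF, 0 °C → rt
Reagents that add atoms: benzyl bromide, BrCc1ccccc1
Why: Williamson etherification of the C3 hydroxyl, which keeps that oxygen from closing onto the aldehyde (lactol) or onto the chalcone (oxa-Michael addition) in steps 10 and 11.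

Step 10
Reactants: 15 (2R,3S,4S)-3,7-bis(benzyloxy)-2-[3,4-bis(benzyloxy)phenyl]-4-[2,3,4-tris(benzyloxy)-6-(1,3-dithian-2-yl)phenyl]-3,4-dihydro-2H-chromene
Product: 16 3,4,5-tris(benzyloxy)-2-{(2R,3S,4S)-3,7-bis(benzyloxy)-2-[3,4-bis(benzyloxy)phenyl]-3,4-dihydro-2H-chromen-4-yl}benzaldehyde
Conditions: MeI, CaCO3, MeCN/H2O, 45 °C
Reagents that add atoms: water, O
Why: Alkylative hydrolysis of the dithiane (S-methylation, then hydrolysis of the sulfonium) is non-oxidative and so should leave the electron-rich rings, the benzyl ethers and the three stereocentres untouched.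

Step 11
Reactants: 16 3,4,5-tris(benzyloxy)-2-{(2R,3S,4S)-3,7-bis(benzyloxy)-2-[3,4-bis(benzyloxy)phenyl]-3,4-dihydro-2H-chromen-4-yl}benzaldehyde, 17 1-[4-(benzyloxy)-2-hydroxyphenyl]ethan-1-one
Product: 19 7-(benzyloxy)-3-hydroxy-2-[3,4,5-tris(benzyloxy)-2-{(2R,3S,4S)-3,7-bis(benzyloxy)-2-[3,4-bis(benzyloxy)phenyl]-3,4-dihydro-2H-chromen-4-yl}phenyl]-4H-chromen-4-one, via chalcone 18 (not isolated)
Conditions: KOH, EtOH/THF, rt → 40 °C; then 30% aq. H2O2, 0 °C → rt
Reagents that add atoms: hydrogen peroxide, OO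
Why: Claisen–Schmidt condensation gives the 2'-hydroxychalcone, and Algar–Flynn–Oyamada oxidative cyclisation with alkaline H2O2 should close the pyrone and install the 3-hydroxyl, the flavonol being favoured because the acetophenone ring has no substituent at its 6'-position.

Step 12
Reactants: 19 7-(benzyloxy)-3-hydroxy-2-[3,4,5-tris(benzyloxy)-2-{(2R,3S,4S)-3,7-bis(benzyloxy)-2-[3,4-bis(benzyloxy)phenyl]-3,4-dihydro-2H-chromen-4-yl}phenyl]-4H-chromen-4-one
Product: 20 2-[2-{(2R,3S,4S)-2-(3,4-dihydroxyphenyl)-3,7-dihydroxy-3,4-dihydro-2H-chromen-4-yl}-3,4,5-trihydroxyphenyl]-3,7-dihydroxy-4H-chromen-4-one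
Conditions: H2 (1 atm), Pd(OH)2/C, THF/MeOH, rt
Reagents that add atoms: none
Why: Hydrogenolysis of the eight benzyl ethers under mild conditions that should leave the cyclic C2–O1 ether, the diarylmethine C4 and the tetrasubstituted pyrone double bond intact, so no stereocentre is touched.

**Compound list**

1 | 2-bromo-4-hydroxybenzaldehyde | O=Cc1ccc(O)cc1Br | starting material
2 | 4-(benzyloxy)-2-bromobenzaldehyde | O=Cc1ccc(OCc2ccccc2)cc1Br | intermediate
3 | 4-(benzyloxy)-2-bromo-1-ethynylbenzene | C#Cc1ccc(OCc2ccccc2)cc1Br | intermediate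
4 | 3,4-bis(benzyloxy)benzaldehyde | O=Cc1ccc(OCc2ccccc2)c(OCc2ccccc2)c1 | starting material
5 | {[4-(benzyloxy)-2-bromophenyl]ethynyl}(ethyl)zinc | CC[Zn]C#Cc1ccc(OCc2ccccc2)cc1Br | intermediate
6 | (1R)-1-[3,4-bis(benzyloxy)phenyl]-3-[4-(benzyloxy)-2-bromophenyl]prop-2-yn-1-ol | O[C@H](c1ccc(OCc2ccccc2)c(OCc2ccccc2)c1)C#Cc1ccc(OCc2ccccc2)cc1Br | intermediate
7 | (1S,2Z)-1-[3,4-bis(benzyloxy)phenyl]-3-[4-(benzyloxy)-2-bromophenyl]prop-2-en-1-ol | O[C@H](c1ccc(OCc2ccccc2)c(OCc2ccccc2)c1)/C=C\c1ccc(OCc2ccccc2)cc1Br | intermediate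
8 | lithium (1S,2Z)-1-[3,4-bis(benzyloxy)phenyl]-3-[4-(benzyloxy)-2,3-didehydrophenyl]prop-2-en-1-olate (aryne) | [Li+].[O-][C@H](c1ccc(OCc2ccccc2)c(OCc2ccccc2)c1)/C=C\C1=CC=C(OCc2ccccc2)C#C1 | intermediate
9 | (2S)-7-(benzyloxy)-2-[3,4-bis(benzyloxy)phenyl]-8-lithio-2H-chromene | O1c2c([Li])c(OCc3ccccc3)ccc2C=C[C@H]1c1ccc(OCc2ccccc2)c(OCc2ccccc2)c1 | intermediate
10 | (2S)-7-(benzyloxy)-2-[3,4-bis(benzyloxy)phenyl]-2H-chromene | O1c2cc(OCc3ccccc3)ccc2C=C[C@H]1c1ccc(OCc2ccccc2)c(OCc2ccccc2)c1 | intermediate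
11 | (2R,3S,4S)-7-(benzyloxy)-2-[3,4-bis(benzyloxy)phenyl]-3,4-dihydro-2H-chromene-3,4-diol (2,3-trans-3,4-cis) | O[C@H]1c2ccc(OCc3ccccc3)cc2O[C@H](c2ccc(OCc3ccccc3)c(OCc3ccccc3)c2)[C@H]1O | intermediate
12 | 3,4,5-tris(benzyloxy)benzaldehyde | O=Cc1cc(OCc2ccccc2)c(OCc2ccccc2)c(OCc2ccccc2)c1 | starting material
13 | 2-[3,4,5-tris(benzyloxy)phenyl]-1,3-dithiane | C1CSC(SC1)c1cc(OCc2ccccc2)c(OCc2ccccc2)c(OCc2ccccc2)c1 | intermediate
14 | (2R,3S,4S)-7-(benzyloxy)-2-[3,4-bis(benzyloxy)phenyl]-4-[2,3,4-tris(benzyloxy)-6-(1,3-dithian-2-yl)phenyl]-3,4-dihydro-2H-chromen-3-ol (all-trans) | C1CSC(SC1)c1cc(OCc2ccccc2)c(OCc2ccccc2)c(OCc2ccccc2)c1[C@@H]1c2ccc(OCc3ccccc3)cc2O[C@H](c2ccc(OCc3ccccc3)c(OCc3ccccc3)c2)[C@H]1O | intermediate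
15 | (2R,3S,4S)-3,7-bis(benzyloxy)-2-[3,4-bis(benzyloxy)phenyl]-4-[2,3,4-tris(benzyloxy)-6-(1,3-dithian-2-yl)phenyl]-3,4-dihydro-2H-chromene | C1CSC(SC1)c1cc(OCc2ccccc2)c(OCc2ccccc2)c(OCc2ccccc2)c1[C@@H]1c2ccc(OCc3ccccc3)cc2O[C@H](c2ccc(OCc3ccccc3)c(OCc3ccccc3)c2)[C@H]1OCc1ccccc1 | intermediate
16 | 3,4,5-tris(benzyloxy)-2-{(2R,3S,4S)-3,7-bis(benzyloxy)-2-[3,4-bis(benzyloxy)phenyl]-3,4-dihydro-2H-chromen-4-yl}benzaldehyde | O=Cc1cc(OCc2ccccc2)c(OCc2ccccc2)c(OCc2ccccc2)c1[C@@H]1c2ccc(OCc3ccccc3)cc2O[C@H](c2ccc(OCc3ccccc3)c(OCc3ccccc3)c2)[C@H]1OCc1ccccc1 | intermediate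
17 | 1-[4-(benzyloxy)-2-hydroxyphenyl]ethan-1-one | CC(=O)c1ccc(OCc2ccccc2)cc1O | starting material
18 | (2E)-1-[4-(benzyloxy)-2-hydroxyphenyl]-3-[3,4,5-tris(benzyloxy)-2-{(2R,3S,4S)-3,7-bis(benzyloxy)-2-[3,4-bis(benzyloxy)phenyl]-3,4-dihydro-2H-chromen-4-yl}phenyl]prop-2-en-1-one (chalcone) | O=C(/C=C/c1cc(OCc2ccccc2)c(OCc2ccccc2)c(OCc2ccccc2)c1[C@@H]1c2ccc(OCc3ccccc3)cc2O[C@H](c2ccc(OCc3ccccc3)c(OCc3ccccc3)c2)[C@H]1OCc1ccccc1)c1ccc(OCc2ccccc2)cc1O | intermediate
19 | 7-(benzyloxy)-3-hydroxy-2-[3,4,5-tris(benzyloxy)-2-{(2R,3S,4S)-3,7-bis(benzyloxy)-2-[3,4-bis(benzyloxy)phenyl]-3,4-dihydro-2H-chromen-4-yl}phenyl]-4H-chromen-4-one | O=c1c(O)c(-c2cc(OCc3ccccc3)c(OCc3ccccc3)c(OCc3ccccc3)c2[C@@H]2c3ccc(OCc4ccccc4)cc3O[C@H](c3ccc(OCc4ccccc4)c(OCc4ccccc4)c3)[C@H]2OCc2ccccc2)oc2cc(OCc3ccccc3)ccc12 | intermediate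
20 | 2-[2-{(2R,3S,4S)-2-(3,4-dihydroxyphenyl)-3,7-dihydroxy-3,4-dihydro-2H-chromen-4-yl}-3,4,5-trihydroxyphenyl]-3,7-dihydroxy-4H-chromen-4-one (CNP0381334.2) | O=c1c(O)c(-c2cc(O)c(O)c(O)c2[C@@H]2c3ccc(O)cc3O[C@H](c3ccc(O)c(O)c3)[C@H]2O)oc2cc(O)ccc12 | target

**Step count**

Total steps: 12. Longest linear sequence: 11 steps (steps 1–6 and 8–12; step 7 is the one-step side branch).

**Steps most likely to fail**

Step 5. What may go wrong: capture of the aryne by the amine instead of the tethered alkoxide, incomplete ortho-lithiation, or base-induced erosion of the C2 configuration through deprotonation of the product at its allylic, benzylic position. Fallback (sets out from 7, comes back at 10): the same C–O bond is closed without an aryne by palladium-catalysed intramolecular etherification of the aryl bromide with the secondary alcohol (Buchwald–Hartwig C–O coupling; Pd(OAc)2, 2-(di-tert-butylphosphino)-1,1'-binaphthyl, Cs2CO3, toluene, 60 °C). Oxidative addition into the C8a–Br bond and C–O reductive elimination again leave the C2–O bond untouched. This detour makes no new compound F0.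

Step 8. What may go wrong: poor facial selectivity at C4 (attack syn to the C3 hydroxyl), and slow capture by the hindered arene position, which would let the cation condense with itself. Fallback (sets out from 11, comes back at 14): 11 is acetylated (Ac2O, pyridine, DMAP) to the 3,4-di-O-acetate F1. TMSOTf (cat.) in CH2Cl2 at −78 °C ionises the 4-acetate; the 3-acetoxy group closes onto C4 as a cis-fused acetoxonium ion and forces 13 to add from the opposite face, giving the 3-O-acetyl C4 adduct F2. K2CO3 in MeOH then removes the acetate to give 14.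

Step 11. What may go wrong: slow aldol condensation of the hindered, electron-rich aldehyde, and in the oxidative cyclisation a 5-exo closure at the α-carbon (the aurone pathway), because the twisted ring B stabilises the β-position poorly. Fallback (sets out from 16 and 17, comes back at 19): the chalcone 18 is made by the Claisen–Schmidt condensation alone and isolated. It is cyclised oxidatively with I2 (cat.) in DMSO at 120 °C to the 3-unsubstituted flavone F3. This is epoxidised with dimethyldioxirane (acetone/CH2Cl2, 0 °C) to the flavone 2,3-epoxide F4, and a trace of TsOH isomerises the epoxide to the 3-hydroxyflavone 19.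

**Further compounds**

F0 | step 5 | none | none
F1 | step 8 | (2R,3R,4S)-7-(benzyloxy)-2-[3,4-bis(benzyloxy)phenyl]-3,4-dihydro-2H-chromene-3,4-diyl diacetate (same spatial arrangement as 11) | CC(=O)O[C@H]1c2ccc(OCc3ccccc3)cc2O[C@H](c2ccc(OCc3ccccc3)c(OCc3ccccc3)c2)[C@H]1OC(C)=O
F2 | step 8 | (2R,3S,4S)-7-(benzyloxy)-2-[3,4-bis(benzyloxy)phenyl]-4-[2,3,4-tris(benzyloxy)-6-(1,3-dithian-2-yl)phenyl]-3,4-dihydro-2H-chromen-3-yl acetate | C1CSC(SC1)c1cc(OCc2ccccc2)c(OCc2ccccc2)c(OCc2ccccc2)c1[C@@H]1c2ccc(OCc3ccccc3)cc2O[C@H](c2ccc(OCc3ccccc3)c(OCc3ccccc3)c2)[C@H]1OC(C)=O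
F3 | step 11 | 7-(benzyloxy)-2-[3,4,5-tris(benzyloxy)-2-{(2R,3S,4S)-3,7-bis(benzyloxy)-2-[3,4-bis(benzyloxy)phenyl]-3,4-dihydro-2H-chromen-4-yl}phenyl]-4H-chromen-4-one | O=c1cc(-c2cc(OCc3ccccc3)c(OCc3ccccc3)c(OCc3ccccc3)c2[C@@H]2c3ccc(OCc4ccccc4)cc3O[C@H](c3ccc(OCc4ccccc4)c(OCc4ccccc4)c3)[C@H]2OCc2ccccc2)oc2cc(OCc3ccccc3)ccc12
F4 | step 11 | 2,3-epoxide of F3 (both epoxide diastereomers; flavan centres 2R,3S,4S) | O=C1C2OC2(c2cc(OCc3ccccc3)c(OCc3ccccc3)c(OCc3ccccc3)c2[C@@H]2c3ccc(OCc4ccccc4)cc3O[C@H](c3ccc(OCc4ccccc4)c(OCc4ccccc4)c3)[C@H]2OCc2ccccc2)Oc2cc(OCc3ccccc3)ccc12
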